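Assumption: (2S)-hesperetin (the aglycone of citrus hesperidin) and (R)-benzyl glycidyl ether are bought at ≥98% ee and checked by chiral HPLC. Flavonolignan locants are used: C7'/C8'/C9' for the C3 chain, 3'/4' for the B-ring oxygens.

## Retrosynthetic overview
1. Open the dioxane of silandrin at O4'–C7'. This gives seco-ether 7, which is closed last by an anodic benzylic C–H / O–CH3 exchange.
2. Disconnect 7 at O3'–C8'. This bond comes from a Mitsunobu inversion between the only free B-ring OH of hesperetin and alcohol 3. The natural 4'-OMe fixes the regiochemistry.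
3. Alcohol 3 comes from an aryl Grignard reagent and (R)-benzyl glycidyl ether, so C8' is bought.
4. Rings A and C, and C2, are bought intact in (2S)-hesperetin.
5. The dioxane is the only ring built. C7' is set last, trans to C8'.

## Route

**Step 1**
Reactants: 1, 1-(benzyloxy)-4-bromo-2-methoxybenzene; 2, (R)-benzyl glycidyl ether
Product: 3, (2R)-1-(benzyloxy)-3-[4-(benzyloxy)-3-methoxyphenyl]propan-2-ol
Conditions: 1, Mg, THF; then CuI (10 mol %), 2, −30 → 0 °C
Reagents that add atoms: none
Why: Cu-catalysed aryl Grignard opening of a terminal epoxide is an SN2 attack at the CH2 carbon, so the bought C–O stereocentre is untouched and 3 is (R).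

**Step 2**
Reactants: 4, (2S)-hesperetin
Product: 5, (2S)-7-(benzyloxy)-5-hydroxy-2-(3-hydroxy-4-methoxyphenyl)-2,3-dihydrochromen-4-one
Conditions: BnOH (1.0 equiv), PPh3, DIAD, THF, 0 °C → rt
Reagents that add atoms: benzyl alcohol, OCc1ccccc1
Why: This is a regioselective Mitsunobu etherification in which 7-OH (pKa ≈ 7.5) is far more acidic than 3'-OH (≈ 10) or the chelated 5-OH, and the neutral medium avoids base-induced chalcone opening, so C2 stays (S).

**Step 3**
Reactants: 5; 3 (1.3 equiv)
Product: 6, (2S)-7-(benzyloxy)-2-[3-({(2S)-1-(benzyloxy)-3-[4-(benzyloxy)-3-methoxyphenyl]propan-2-yl}oxy)-4-methoxyphenyl]-5-hydroxy-2,3-dihydrochromen-4-one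
Conditions: PPh3, DIAD, toluene–THF, 0 °C → rt
Reagents that add atoms: none
Why: In this Mitsunobu aryl ether synthesis, 3'-OH is the only free unchelated phenol (O4' carries the natural methyl group) and displaces the activated secondary alcohol by SN2 with inversion, so (R)-3 becomes (S) at C8' and the O3'–C8' regiochemistry is fixed.

**Step 4**
Reactants: 6
Product: 7, (2S)-5,7-dihydroxy-2-(3-{[(2S)-1-hydroxy-3-(4-hydroxy-3-methoxyphenyl)propan-2-yl]oxy}-4-methoxyphenyl)-2,3-dihydrochromen-4-one
Conditions: H2 (1 atm), 10% Pd/C, EtOAc–MeOH, rt
Reagents that add atoms: none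
Why: Neutral catalytic hydrogenolysis removes the three O-benzyl groups, while the aryl methyl ethers, the secondary alkyl aryl ether, the ketone and both stereocentres are inert.

**Step 5**
Reactants: 7
Product: 8, silandrin, (2S)-2-[(2R,3R)-2-(4-hydroxy-3-methoxyphenyl)-3-(hydroxymethyl)-2,3-dihydro-1,4-benzodioxin-6-yl]-5,7-dihydroxy-2,3-dihydrochromen-4-one
Conditions: DDQ (20 mol %), Et4NOTs (0.1 M), TFA (5 equiv), MeCN–HFIP 4:1 (5 mM), divided cell, RVC(+)/Pt(−), +0.9 V vs Ag/AgCl, 2.2 F mol⁻¹, 40 °C (by-products MeOTs and H2)
Reagents that add atoms: none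
Why: Proposed new method: anodic, DDQ-relayed dehydrogenative and demethylative benzylic C–H aryloxylation, in which DDQ (re-oxidised at the anode, H2 evolved at the cathode) abstracts hydride only from the one free 4-alkylguaiacol (the B ring is a dialkyl catechol ether about 0.3 V or more harder to oxidise, so C2–H is safe, and the A ring is acyl-deactivated) to give the same p-quinone methide used in the biosynthesis; after protonation every external capture (TsO⁻, CF3CO2⁻, HFIP) is reversible, C-attack at C2' would be 5-endo, and no base is present to form the enol ether, so the cation is funnelled through six-membered capture by the pre-organised 4'-OMe oxygen to an aryl(methyl)oxonium ion that tosylate demethylates irreversibly, forming O4'–C7'; the chair transition state with aryl and CH2OH equatorial, backed by acid-reversible ionisation of the p-hydroxybenzyl aryl ether, places C7' trans to the bought C8' centre (7'R,8'R) while C8' and C2 are untouched; the closest known reaction types are Ag2O/DDQ quinone-methide closures of free catechol monoethers to trans-benzodioxanes, benzylic oxidations with electro-regenerated DDQ, and MeO-n neighbouring-group (demethylative) cyclisations such as the acid/LiBr conversion of lignin β-O-4 guaiacyl ethers into benzodioxanes.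

## Compound list
1 | 1-(benzyloxy)-4-bromo-2-methoxybenzene | COc1cc(Br)ccc1OCc1ccccc1 | starting material
2 | (R)-benzyl glycidyl ether | C1[C@@H](O1)COCc2ccccc2 | starting material
3 | (2R)-1-(benzyloxy)-3-[4-(benzyloxy)-3-methoxyphenyl]propan-2-ol | O[C@H](Cc1ccc(OCc2ccccc2)c(OC)c1)COCc1ccccc1 | intermediate
4 | (2S)-hesperetin | COc1ccc(cc1O)[C@@H]1CC(=O)c2c(O)cc(O)cc2O1 | starting material
5 | (2S)-7-O-benzylhesperetin | COc1ccc(cc1O)[C@@H]1CC(=O)c2c(O)cc(OCc3ccccc3)cc2O1 | intermediate
6 | tri-O-benzyl 3'-O-[(S)-C8'] seco-ether | COc1ccc(cc1O[C@@H](Cc1ccc(OCc2ccccc2)c(OC)c1)COCc1ccccc1)[C@@H]1CC(=O)c2c(O)cc(OCc3ccccc3)cc2O1 | intermediate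
7 | debenzylated seco-ether (2S, 8'S; 4'-OMe) | COc1ccc(cc1O[C@@H](Cc1ccc(O)c(OC)c1)CO)[C@@H]1CC(=O)c2c(O)cc(O)cc2O1 | intermediate
8 | silandrin (2S, 7'R, 8'R) | COc1cc([C@H]2Oc3ccc([C@@H]4CC(=O)c5c(O)cc(O)cc5O4)cc3O[C@@H]2CO)ccc1O | target

## Totals
Total steps: 5. Longest linear sequence: 4 (4 → 5 → 6 → 7 → 8, or 1/2 → 3 → 6 → 7 → 8).

## Steps most likely to fail
1. **Step 5 (the new step).**
   - Risk: capture by the methyl ether oxygen may be too slow. The cation could then drift to the enol ether or a Hibbert-type ketone, which erodes C8'. It could also alkylate A rings intermolecularly, or product 8 could be over-oxidised.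
   - Fallback (known chemistry only): stop using OMe as the nucleophile and exchange the methyl for benzyl before the union.
     - The exchange sequence is hesperetin → 3',7-bis(2-nosylate) → BBr3 → 4'-OBn → PhSH/K2CO3.
     - Steps 2–4 then run unchanged and give the free 4'-OH seco-phenol.
     - The ring is closed with stoichiometric Ag2O or DDQ, the established quinone-methide closure of catechol monoethers to trans-benzodioxanes. This costs 4 extra steps.
2. **Step 3 (Mitsunobu).**
   - Risk: a hindered homobenzylic secondary alcohol with an ortho-substituted phenol may eliminate to the styrene or give low conversion.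
   - Fallback: replace the redox condensation with a sulfonate displacement. Convert 3 to its 4-nitrobenzenesulfonate and displace it with the caesium phenoxide of 5 in MeCN at rt. This is a plain SN2 with the same inversion; monitor the ee at C2.
3. **Step 2 (7-O selectivity and quality of 4).**
   - Risk: bis-alkylation, or commercial hesperetin lots that are partly racemic.
   - Fallback: start from hesperidin, whose 7-O-rutinoside already blocks O7. The 2S epimer can be upgraded by recrystallisation because the sugar makes the C2 epimers diastereomers. Use hesperidin directly as the phenol in Step 3, and cleave the sugar with H2SO4/MeOH after the union and before Step 5.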